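Ring A (the cyclohexadienone; C1 ketone, C2 hexanoyl-bearing, C3, quaternary C4, C5, bridge-bearing C6) is treated as a folded polyketide. C3–C4–C5 is a methyl(prenyl)malonyl unit and C6–C1–C2 with its acyl chain is nonane-2,4-dione. In one operation the diketone 1,3-dianion is acylated at its methyl terminus by an enantiopure malonic half-ester chloride (C5–C6 bond) and the resulting 3,5,7-triketo ester closes ring A by Claisen condensation (C2–C3 bond). Because chloride and ester are differentiated, the order of the two acylations transcribes the acyclic quaternary configuration into the ring. A Mannich-type methylene bridge to the aromatic acylphloroglucinol ends the synthesis.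

Key step: step 6

Remark: ring A compounds are drawn as one enol tautomer; the sense of induction in step 3 is assigned by analogy with allylations of the same malonate class, and the (R,R)-catalyst is equally available should it prove opposite.

Step 1
Reactants: 1 2,2,5-trimethyl-1,3-dioxane-4,6-dione
Product: 2 3-tert-butoxy-2-methyl-3-oxopropanoic acid (racemic)
Conditions: t-BuOH, reflux
Reagents that add atoms: tert-butanol, CC(C)(C)O
Why: tert-Butanol adds to a ring carbonyl of the cyclic isopropylidene malonate and acetone is lost (alcoholysis, a nucleophilic acyl substitution), giving the half-ester whose labile methine centre is racemic and is erased by enolisation in step 3.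

Step 2
Reactants: 2 3-tert-butoxy-2-methyl-3-oxopropanoic acid; 3 2,2-diphenylethanol
Product: 4 1-tert-butyl 3-(2,2-diphenylethyl) 2-methylpropanedioate (racemic)
Conditions: DCC, DMAP (cat.), CH2Cl2, 0 → 23 °C
Reagents that add atoms: none
Why: Steglich esterification (carbodiimide activation, acyl transfer through the N-acylpyridinium) couples the half-acid with the primary alcohol under conditions too mild for decarboxylation or loss of the tert-butyl ester.

Step 3
Reactants: 4 1-tert-butyl 3-(2,2-diphenylethyl) 2-methylpropanedioate; 5 1-bromo-3-methylbut-2-ene (prenyl bromide)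
Product: 6 1-tert-butyl 3-(2,2-diphenylethyl) (2S)-2-methyl-2-(3-methylbut-2-en-1-yl)propanedioate
Conditions: (S,S)-3,4,5-trifluorophenyl-NAS bromide (N-spiro bis(binaphthyl) quaternary ammonium bromide, 5 mol %), 50% aq KOH, toluene, −40 °C
Reagents that add atoms: none
Why: Enantioselective phase-transfer alkylation, in which the potassium enolate of 4 is extracted as a tight ion pair with the C2-symmetric chiral ammonium cation that shields one enolate face while the two unlike ester groups fix the enolate orientation, so that SN2 attack on the primary allylic bromide should set the quaternary centre as (S) under catalyst control.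

Step 4
Reactants: 6 1-tert-butyl 3-(2,2-diphenylethyl) (2S)-2-methyl-2-(3-methylbut-2-en-1-yl)propanedioate
Product: 8 (2R)-2-[(2,2-diphenylethoxy)carbonyl]-2,5-dimethylhex-4-enoic acid, via trimethylsilyl ester 7 (not isolated)
Conditions: TMSOTf, 2,6-lutidine, CH2Cl2, 0 °C; then aq citric acid
Reagents that add atoms: none
Why: The silyl triflate activates the tert-butyl ester so that 2-methylpropene is lost (E1-type tert-butyl ester cleavage) and the silyl ester is hydrolysed on work-up, the primary 2,2-diphenylethyl ester being inert and the lutidine buffer keeping the prenyl alkene from protonation and lactonisation.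

Step 5
Reactants: 8 (2R)-2-[(2,2-diphenylethoxy)carbonyl]-2,5-dimethylhex-4-enoic acid
Product: 9 2,2-diphenylethyl (2S)-2-(chlorocarbonyl)-2,5-dimethylhex-4-enoate
Conditions: 1-chloro-N,N,2-trimethylprop-1-en-1-amine, CH2Cl2, 0 → 23 °C; concentrated and used crude
Reagents that add atoms: 1-chloro-N,N,2-trimethylprop-1-en-1-amine, CC(C)=C(Cl)N(C)C
Why: The alpha-chloroenamine converts the acid into the acid chloride through an acyloxyiminium chloride under neutral conditions (nucleophilic acyl substitution), so that no hydrogen chloride adds to the prenyl alkene and the quaternary centre, having no alpha-hydrogen, cannot epimerise.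

Step 6
Reactants: 9 2,2-diphenylethyl (2S)-2-(chlorocarbonyl)-2,5-dimethylhex-4-enoate; 10 nonane-2,4-dione
Product: 13 (4R)-2-hexanoyl-3,5-dihydroxy-4-methyl-4-(3-methylbut-2-en-1-yl)cyclohexa-2,5-dien-1-one, via dilithium dienolate 11 (not isolated), via triketo ester 12 (not isolated)
Conditions: 10 (2.2 equiv), LiN(iPr)2 (4.4 equiv, commercial solution), THF, 0 °C; then 9, −78 °C; then 23 → 60 °C; 1 M HCl work-up
Reagents that add atoms: none
Why: The kinetic 1,3-dianion 11 attacks the acid chloride of 9 with its methyl-derived terminal carbon, its most nucleophilic site, to form the C5–C6 bond; excess 11 then deprotonates triketo ester 12 at C6 and C2, and on warming C2 of this dianion adds to the remaining ester carbonyl and expels 2,2-diphenylethoxide (intramolecular Claisen condensation of Dieckmann type), the whole amounting to a [3+3] annulation. The closest known reaction types are the terminal acylation of beta-diketone dianions to 1,3,5-triketones and the Dieckmann-type cyclisation of 3,5-diketo esters to cyclohexane-1,3,5-triones and acylphloroglucinols, which mirrors the biosynthetic folding of a tetraketide chain. Ring A closes in a 6-(enolendo)-exo-trig mode through the C2–C3 bond. No stereocentre is formed: the quaternary C4 set in step 3 has no alpha-hydrogen and is carried through, and its sense in the ring is fixed because the chloride carbonyl becomes C5 and the ester carbonyl becomes C3. The step needs chemoselectivity of the first attack for chloride over ester, secured by their large reactivity gap at −78 °C, second deprotonation of 10 at CH3 and not at the pentyl CH2, secured by the higher kinetic acidity of the methyl group, and C- over O-cyclisation, secured because an enol lactone is reopened by the liberated alkoxide whereas the trione leaves the equilibrium as a doubly stabilised dianion. Retro-Claisen cleavage at C4 is suppressed for the same reason, both flanking carbonyls being enolate-bound.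

Step 7
Reactants: 14 benzene-1,3,5-triol (phloroglucinol); 15 butanoyl chloride
Product: 16 1-(2,4,6-trihydroxyphenyl)butan-1-one
Conditions: AlCl3 (4 equiv), PhNO2/CH2Cl2, 0 → 23 °C; then ice/aq HCl
Reagents that add atoms: none
Why: Friedel–Crafts acylation of the threefold activated arene should stop after one acyl group because the chelated aryl ketone deactivates the ring.

Step 8
Reactants: 16 1-(2,4,6-trihydroxyphenyl)butan-1-one
Product: 17 1-(2,6-dihydroxy-4-methoxyphenyl)butan-1-one
Conditions: Me2SO4 (1.0 equiv), K2CO3 (1.0 equiv), acetone, 23 → 56 °C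
Reagents that add atoms: dimethyl sulfate, COS(=O)(=O)OC
Why: Williamson-type O-methylation takes place at the 4-hydroxyl, which is the most acidic and the only one not held in a hydrogen bond to the ketone, so that one equivalent of dimethyl sulfate should give the 4-methyl ether.

Step 9
Reactants: 13 (4R)-2-hexanoyl-3,5-dihydroxy-4-methyl-4-(3-methylbut-2-en-1-yl)cyclohexa-2,5-dien-1-one; 17 1-(2,6-dihydroxy-4-methoxyphenyl)butan-1-one
Product: 20 (4R)-6-[(3-butanoyl-2,4-dihydroxy-6-methoxyphenyl)methyl]-2-hexanoyl-3,5-dihydroxy-4-methyl-4-(3-methylbut-2-en-1-yl)cyclohexa-2,5-dien-1-one, via Mannich base 18 (not isolated), via methylidene trione 19 (not isolated)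
Conditions: dimethyl(methylidene)ammonium iodide (1.0 equiv), MeCN, 0 → 23 °C; then 17 (3 equiv), 80 °C
Reagents that add atoms: dimethyl(methylidene)ammonium iodide, C=[N+](C)C.[I-]
Why: Mannich aminomethylation at C6, the only free nucleophilic carbon of ring A, is followed on heating by loss of dimethylamine to the exocyclic enone 19, which is trapped in a Friedel–Crafts-type conjugate addition by the single kind of free, doubly activated position of excess 17, the quaternary C4 being untouched.

Compound list
1 | 2,2,5-trimethyl-1,3-dioxane-4,6-dione | CC1C(=O)OC(C)(C)OC1=O | starting material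
2 | 3-tert-butoxy-2-methyl-3-oxopropanoic acid (racemic) | CC(C(=O)O)C(=O)OC(C)(C)C | intermediate
3 | 2,2-diphenylethanol | OCC(c1ccccc1)c1ccccc1 | starting material
4 | 1-tert-butyl 3-(2,2-diphenylethyl) 2-methylpropanedioate (racemic) | CC(C(=O)OCC(c1ccccc1)c1ccccc1)C(=O)OC(C)(C)C | intermediate
5 | 1-bromo-3-methylbut-2-ene | CC(C)=CCBr | starting material
6 | 1-tert-butyl 3-(2,2-diphenylethyl) (2S)-2-methyl-2-(3-methylbut-2-en-1-yl)propanedioate | O=C(OCC(c1ccccc1)c1ccccc1)[C@](C)(CC=C(C)C)C(=O)OC(C)(C)C | intermediate
7 | 2,2-diphenylethyl trimethylsilyl (2S)-2-methyl-2-(3-methylbut-2-en-1-yl)propanedioate (not isolated) | O=C(OCC(c1ccccc1)c1ccccc1)[C@](C)(CC=C(C)C)C(=O)O[Si](C)(C)C | intermediate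
8 | (2R)-2-[(2,2-diphenylethoxy)carbonyl]-2,5-dimethylhex-4-enoic acid | O=C(OCC(c1ccccc1)c1ccccc1)[C@](C)(CC=C(C)C)C(=O)O | intermediate
9 | 2,2-diphenylethyl (2S)-2-(chlorocarbonyl)-2,5-dimethylhex-4-enoate | O=C(OCC(c1ccccc1)c1ccccc1)[C@](C)(CC=C(C)C)C(=O)Cl | intermediate
10 | nonane-2,4-dione | CCCCCC(=O)CC(C)=O | starting material
11 | dilithium nona-1,3-diene-2,4-diolate, the 1,3-dianion of 10 (not isolated) | [Li+].[Li+].C=C([O-])C=C([O-])CCCCC | intermediate
12 | 2,2-diphenylethyl (2R)-2-methyl-2-(3-methylbut-2-en-1-yl)-3,5,7-trioxododecanoate (formed as its lithium dienolate, not isolated) | O=C(OCC(c1ccccc1)c1ccccc1)[C@](C)(CC=C(C)C)C(=O)CC(=O)CC(=O)CCCCC | intermediate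
13 | (4R)-2-hexanoyl-3,5-dihydroxy-4-methyl-4-(3-methylbut-2-en-1-yl)cyclohexa-2,5-dien-1-one | CCCCCC(=O)C1=C(O)[C@](C)(CC=C(C)C)C(O)=CC1=O | intermediate
14 | benzene-1,3,5-triol | Oc1cc(O)cc(O)c1 | starting material
15 | butanoyl chloride | CCCC(=O)Cl | starting material
16 | 1-(2,4,6-trihydroxyphenyl)butan-1-one | CCCC(=O)c1c(O)cc(O)cc1O | intermediate
17 | 1-(2,6-dihydroxy-4-methoxyphenyl)butan-1-one | CCCC(=O)c1c(O)cc(OC)cc1O | intermediate
18 | (4R)-6-[(dimethylamino)methyl]-2-hexanoyl-3,5-dihydroxy-4-methyl-4-(3-methylbut-2-en-1-yl)cyclohexa-2,5-dien-1-one (not isolated) | CCCCCC(=O)C1=C(O)[C@](C)(CC=C(C)C)C(O)=C(CN(C)C)C1=O | intermediate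
19 | (6S)-4-hexanoyl-5-hydroxy-6-methyl-2-methylidene-6-(3-methylbut-2-en-1-yl)cyclohex-4-ene-1,3-dione (not isolated) | CCCCCC(=O)C1=C(O)[C@](C)(CC=C(C)C)C(=O)C(=C)C1=O | intermediate
20 | (4R)-6-[(3-butanoyl-2,4-dihydroxy-6-methoxyphenyl)methyl]-2-hexanoyl-3,5-dihydroxy-4-methyl-4-(3-methylbut-2-en-1-yl)cyclohexa-2,5-dien-1-one | CCCCCC(=O)C1=C(O)[C@](C)(CC=C(C)C)C(O)=C(Cc2c(OC)cc(O)c(C(=O)CCC)c2O)C1=O | target

Total step count: 9. Longest linear sequence: 7 steps (steps 1 to 6, then step 9).

Steps most likely to fail

Step 6. The ring-closing acylation of the lithium dianion onto the neopentyl-type ester may stall at the open chain or divert to O-acylation. Some of dianion 11 may also attack the ester carbonyl before the chloride, which would erode enantiopurity. The fallback gives up the one-pot annulation and separates chain assembly from ring closure, setting out from acid 8. 1,1'-Carbonyldiimidazole in THF should give the acyl imidazole 2,2-diphenylethyl (2R)-2-(imidazole-1-carbonyl)-2,5-dimethylhex-4-enoate F1, a milder and more discriminating acyl donor. F1 is added to dianion 11 at −78 °C and the mixture is quenched cold with acetic acid, so that triketo ester 12 is isolated. A separate Claisen condensation of 12 with KOtBu in THF at 50 °C, under equilibrating conditions, then closes ring A and returns to the route at 13.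

Step 9. The enone methide from the valuable trione may self-condense, or the arene may be alkylated at both of its free positions. The fallback reverses the roles of the partners, setting out from 17. Aminomethylation of 17 with one equivalent of dimethyl(methylidene)ammonium iodide in MeCN should give 1-{3-[(dimethylamino)methyl]-2,6-dihydroxy-4-methoxyphenyl}butan-1-one F2. Heating F2 with 13 in dioxane at 100 °C expels dimethylamine to the ortho-quinone methide 2-butanoyl-3-hydroxy-5-methoxy-6-methylidenecyclohexa-2,4-dien-1-one F3. F3 is captured by C6 of 13, the only nucleophilic carbon of ring A, and the route is rejoined at 20.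

Step 3. Facial discrimination of the ion-paired enolate toward the small prenyl electrophile may be insufficient, or the esters may be partly saponified by the concentrated base. The fallback replaces asymmetric catalysis by classical resolution, setting out from 4. Alkylation with 5 (K2CO3, DMF, 23 °C) gives the racemic diester 1-tert-butyl 3-(2,2-diphenylethyl) 2-methyl-2-(3-methylbut-2-en-1-yl)propanedioate F4. TMSOTf and 2,6-lutidine convert F4 through the racemic silyl ester 2,2-diphenylethyl trimethylsilyl 2-methyl-2-(3-methylbut-2-en-1-yl)propanedioate F5 into the racemic acid 2-[(2,2-diphenylethoxy)carbonyl]-2,5-dimethylhex-4-enoic acid F6. Crystallisation with the appropriate enantiomer of 1-phenylethylamine should deposit the less soluble salt, 1-phenylethylammonium (2R)-2-[(2,2-diphenylethoxy)carbonyl]-2,5-dimethylhex-4-enoate F7. The diastereomeric salt 1-phenylethylammonium (2S)-2-[(2,2-diphenylethoxy)carbonyl]-2,5-dimethylhex-4-enoate F8 stays in the mother liquor. Acidification of F7 returns to the route at 8.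

Further compounds
F1 | step 6 | 2,2-diphenylethyl (2R)-2-(imidazole-1-carbonyl)-2,5-dimethylhex-4-enoate | O=C(OCC(c1ccccc1)c1ccccc1)[C@](C)(CC=C(C)C)C(=O)n1ccnc1
F2 | step 9 | 1-{3-[(dimethylamino)methyl]-2,6-dihydroxy-4-methoxyphenyl}butan-1-one | CCCC(=O)c1c(O)cc(OC)c(CN(C)C)c1O
F3 | step 9 | 2-butanoyl-3-hydroxy-5-methoxy-6-methylidenecyclohexa-2,4-dien-1-one | CCCC(=O)C1=C(O)C=C(OC)C(=C)C1=O
F4 | step 3 | 1-tert-butyl 3-(2,2-diphenylethyl) 2-methyl-2-(3-methylbut-2-en-1-yl)propanedioate (racemic) | O=C(OCC(c1ccccc1)c1ccccc1)C(C)(CC=C(C)C)C(=O)OC(C)(C)C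
F5 | step 3 | 2,2-diphenylethyl trimethylsilyl 2-methyl-2-(3-methylbut-2-en-1-yl)propanedioate (racemic) | O=C(OCC(c1ccccc1)c1ccccc1)C(C)(CC=C(C)C)C(=O)O[Si](C)(C)C
F6 | step 3 | 2-[(2,2-diphenylethoxy)carbonyl]-2,5-dimethylhex-4-enoic acid (racemic) | O=C(OCC(c1ccccc1)c1ccccc1)C(C)(CC=C(C)C)C(=O)O
F7 | step 3 | 1-phenylethylammonium (2R)-2-[(2,2-diphenylethoxy)carbonyl]-2,5-dimethylhex-4-enoate (configuration of the amine not encoded in the SMILES of F7 and F8) | O=C(OCC(c1ccccc1)c1ccccc1)[C@](C)(CC=C(C)C)C(=O)[O-].CC([NH3+])c1ccccc1
F8 | step 3 | 1-phenylethylammonium (2S)-2-[(2,2-diphenylethoxy)carbonyl]-2,5-dimethylhex-4-enoate | O=C(OCC(c1ccccc1)c1ccccc1)[C@@](C)(CC=C(C)C)C(=O)[O-].CC([NH3+])c1ccccc1
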